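## Retrosynthetic overview
1. The target is 2-hydroxy-5-methoxy-3-nonadecyl-1,4-benzoquinone. It is achiral and its only ring is the quinone.
2. Last disconnection: the C5–OMe bond. It comes from site-selective acid-catalysed methanolysis of the unhindered vinylogous acid in 2,5-dihydroxy-3-nonadecyl-1,4-benzoquinone.
3. Key C–C disconnection: the ring C3–CH2 bond. It comes from a three-component reductive alkylation of 2,5-dihydroxy-1,4-benzoquinone with nonadecanal and Hantzsch ester.
4. Nonadecanal is made fresh by oxidising commercial 1-nonadecanol.
5. No ring is formed, because the six-membered quinone ring is purchased intact.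

Assumptions:
- The SMILES has 20 carbons before the ring-closure digit, so the side chain is 19 carbons (n-nonadecyl) plus ring C3. The formula is C26H44O4.
- The molecule has no stereocentres or stereogenic double bonds, so "single enantiomer" does not apply and no stereocontrol is needed.

## Route

**Step 1**
Reactants: **1**, 1-nonadecanol
Product: **2**, nonadecanal
Conditions: TEMPO (10 mol %), PhI(OAc)2 (1.1 equiv), CH2Cl2, rt, 3 h. Pass through a short silica plug and use at once.
Reagents that add atoms: none
Why: This is an oxoammonium-mediated (TEMPO/BAIB, Piancatelli–Margarita) oxidation of a primary alcohol. It stops at the aldehyde because no aldehyde hydrate forms in anhydrous CH2Cl2, and it runs at rt, where the waxy alcohol stays dissolved.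

**Step 2**
Reactants: **2**, nonadecanal (1.0 equiv, added slowly); **3**, 2,5-dihydroxy-1,4-benzoquinone (1.5 equiv)
Product: **4**, 2,5-dihydroxy-3-nonadecyl-1,4-benzoquinone
Conditions: L-proline (20 mol %), Hantzsch ester (diethyl 2,6-dimethyl-1,4-dihydropyridine-3,5-dicarboxylate, 1.1 equiv), CH2Cl2, rt, 24 h. Stir open to air, filter off excess **3**, wash with dilute HCl, then chromatograph or recrystallise.
Reagents that add atoms: none. The Hantzsch ester delivers only hydrogen, and the aldehyde oxygen leaves as water.
Why: This is an organocatalytic three-component reductive alkylation.
- Proline-iminium Knoevenagel condensation occurs at the nucleophilic C3 of the vinylogous acid and gives a very electrophilic alkylidene (quinone-methide-type) intermediate.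
- The Hantzsch ester reduces this intermediate by conjugate hydride transfer faster than a second quinone can add to it.
- Excess **3** and slow aldehyde addition suppress 3,6-dialkylation.
- No stereocentre is created.

**Step 3**
Reactants: **4**, 2,5-dihydroxy-3-nonadecyl-1,4-benzoquinone
Product: **5**, Irisoquin-C (2-hydroxy-5-methoxy-3-nonadecyl-1,4-benzoquinone)
Conditions: MeOH, cat. conc. H2SO4, reflux, 3–6 h (follow by TLC). Cool and collect the crystalline product, then recrystallise.
Reagents that add atoms: methanol, CO
Why: This is a Fischer-type vinylogous esterification, in which MeOH adds to the protonated hydroxyquinone and water is eliminated.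
- It occurs readily at C5, which is flanked by C6–H.
- The C2–OH next to the alkyl chain is sterically and electronically deactivated. This matches the known inertness of 3-alkyl-2-hydroxyquinones to MeOH/H+.
- Both tautomers of **4** lead to the same 5-O-methyl product.
- The quinone and the saturated chain are inert to these conditions.

## Compound list
1 | 1-nonadecanol | CCCCCCCCCCCCCCCCCCCO | starting material
2 | nonadecanal | CCCCCCCCCCCCCCCCCCC=O | intermediate
3 | 2,5-dihydroxy-1,4-benzoquinone | O=C1C=C(O)C(=O)C=C1O | starting material
4 | 2,5-dihydroxy-3-nonadecyl-1,4-benzoquinone | CCCCCCCCCCCCCCCCCCCC1=C(O)C(=O)C=C(O)C1=O | intermediate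
5 | Irisoquin-C, 2-hydroxy-5-methoxy-3-nonadecyl-1,4-benzoquinone (achiral) | CCCCCCCCCCCCCCCCCCCC1=C(O)C(=O)C=C(OC)C1=O | target

## Summary
Total step count: 3. This falls to 2 if nonadecanal is bought rather than made.
Longest linear sequence: 3 steps (1 → 2 → 4 → 5).

Steps most likely to fail, highest risk first:

1. **Step 2.**
   - Risks: mono- versus 3,6-dialkylation, alkylidene-bis-quinone adducts, and poor solubility of **3**.
   - Fallback: build the substitution pattern on an arene instead. Lithiate 1,2,4,5-tetramethoxybenzene (n-BuLi, THF/HMPA) and alkylate it with 1-bromononadecane. CAN oxidation then gives 2,5-dimethoxy-3-nonadecyl-1,4-benzoquinone. Finally, selectively hydrolyse the twisted 2-OMe next to the chain with HClO4 to reach **5**, or use NaOH to rejoin the route at **4**.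

2. **Step 3.**
   - Risks: O-regioselectivity, over-methylation to the 2,5-dimethyl ether, and incomplete conversion.
   - Fallback: reverse the order of events so that C–C bond formation fixes the regiochemistry. Prepare 2-hydroxy-5-methoxy-1,4-benzoquinone by Thiele–Winter acetoxylation of 2-methoxy-1,4-benzoquinone, followed by methanolysis and air oxidation. Use it in the Step 2 reductive alkylation. Its only enolic C-nucleophilic site is C3, so **5** forms directly.

3. **Step 1.**
   - Risks: over-oxidation, ester by-products, and aldehyde degradation or oligomerisation on handling.
   - Fallback: generate the aldehyde by C=C cleavage instead of alcohol oxidation. Ozonolysis of commercial 1-eicosene (O3, CH2Cl2, −78 °C, then PPh3 or Me2S) gives nonadecanal, which is carried directly into Step 2.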